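Its constants were drawn at random within sensible limits; the rest is arithmetic.

**The ratio.** The decomposition constant of second reagent divided by its capture constant with intermediate A is a concentration, 0.200 mM, the break-even level: with [intermediate A] at this level, second reagent is captured as fast as it decomposes, and above this level it is captured faster.

substrate 0.50 mM; partner 1.50 mM; second reagent 0.750 mM; solid third reagent 0.500 mM; time 10 min

* how much target there is at 10 min, in percent of the substrate charged
* how much intermediate A there is at 10 min, in percent of the substrate charged

- for target the crystals are counted in
- as a solid, counted per litre of solution: crystals, solid third reagent
- at the start none of the solid third reagent is in solution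
- run time (flask): 10 min

    substrate + partner → intermediate A (k1 = 33 /M/s)
    second reagent + intermediate A → intermediate B (k2 = 140 /M/s)
    third reagent + intermediate B → target (k3 = 150 /M/s)
    crystals ⇌ target, rate k4*(cs4 - [target]) while solid is left; crystals form when [target] > cs4 (cs4 = 0.17 mM, k4 = 1.8 /s)
    second reagent → decomposed reagent (k5 = 0.028 /s)
    solid third reagent ⇌ third reagent, rate k6*(cs6 - [third reagent]) while solid is left; crystals form when [third reagent] > cs6 (cs6 = 0.16 mM, k6 = 1.9 /s)

**Two flasks.** Your flask holds 1.50 equivalents of second reagent on substrate, and the neighbour with 0.45 mM holds 0.900. Counting equivalents, your flask could finish and the neighbour could not. But the half-life of second reagent by decomposition alone, 0.41 min, is about twice that of substrate by its reaction with partner as charged, 0.23 min, so in both flasks second reagent decomposes while intermediate A is still forming, and both should end below the count.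

**Frozen reckoning.** I freeze [partner] at its charge, 3.00 times the substrate. Formation of intermediate A is then pseudo-first-order, with a mean wait of 0.337 min. Of the charge in your flask, I count 0.426 mM of second reagent as surviving that wait. I also freeze [third reagent] at its solubility, which gives intermediate B a half-life of 0.481 min, shorter than the run, so each capture ends as target. The surviving reagent splits as [intermediate A] to the break-even level, with [intermediate A] frozen at the substrate charge less half the amount captured. Solving this gives 0.275 mM captured: 54.9 % target and 45.1 % intermediate A.

**The forecast.** It gives 56.5 % target (53 % to 60 %) and 43.5 % intermediate A (40 % to 47 %), slightly more target than my figure. Its ground: “The second reagent decomposes within about a minute, on the same timescale that intermediate A forms”.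

**The result.** Your flask gives 57.3 % target and 42.7 % intermediate A, so the forecast held on both.

**The race.** In your flask, half of the turnover of substrate into intermediate A is done by 0.259 min, earlier than the half-life of second reagent by decomposition alone. The final [intermediate A] of your flask, 0.213 mM, stands just above the break-even level of 0.200 mM.

**Second flask.** In the neighbour with 0.45 mM, the break-even level and the wait stay the same, and I count 0.256 mM of second reagent as surviving. The same split gives 34.5 % target. The computed neighbour gives 38.8 % target and 61.2 % intermediate A.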